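**Plan**
- Retrosynthesis: the three phenol protecting groups come off first, then both vinyl groups are traced back to C–B bonds, then both C(quaternary)–CH2 bonds to the homogeranyl chains are cut in one operation, and last the diaryl ether C–O bond between ring A (the trioxygenated ring) and ring B is cut.
- Enabling feature: each quaternary carbon (on C1 of ring A and on C3 of ring B) is benzylic and carries a CH3 group, so each is the carbinol carbon of a 1-arylethyl carbamate.
- Forward: two aryl methyl ketones are reduced separately, the halves are joined by a copper-catalysed diaryl ether coupling, both alcohols are carbamoylated together, both chains are attached by a double lithiation–borylation, boron is exchanged for vinyl, and the phenols are freed. No ring is formed in the route.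
- Stereochemistry: the (R) centre on ring A and the (S) centre on ring B come from (R,R)- and (S,S)-configured ruthenium transfer-hydrogenation catalysts. They are relayed by retentive borylation, invertive 1,2-shift and retentive Zweifel olefination. Both E olefins come from geraniol.

Key step: step 13

Assumption: the halves are used at the enantiomeric purity the two reductions deliver; because two enantioenriched halves are joined, most of the minor enantiomers should end up in diastereomers of the coupled diol, removable by chromatography. Abbreviations: MOM = methoxymethyl, pin = pinacolato.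

**Step 1**
Reactants: 1 acetovanillone
Product: 2 5-iodoacetovanillone, 1-(4-hydroxy-3-iodo-5-methoxyphenyl)ethanone
Conditions: NIS (1.05 equiv), TFA (cat.), MeCN, rt
Reagents that add atoms: N-iodosuccinimide, O=C1CCC(=O)N1I
Why: Electrophilic aromatic iodination should go to the only free position ortho to the phenol, the strongest director, since the para position carries the acetyl group.

**Step 2**
Reactants: 2 5-iodoacetovanillone
Product: 3 1-(3,4-dihydroxy-5-iodophenyl)ethanone
Conditions: BBr3 (3 equiv), CH2Cl2, −78 °C → rt; H2O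
Reagents that add atoms: none
Why: Lewis-acid cleavage of the aryl methyl ether (bromide attacks the O-methyl of the boron-complexed ether) should free the catechol, and the aryl iodide and the aryl ketone are inert to BBr3.

**Step 3**
Reactants: 3 1-(3,4-dihydroxy-5-iodophenyl)ethanone
Product: 4 1-[3-iodo-4,5-bis(methoxymethoxy)phenyl]ethanone
Conditions: MOMCl (3 equiv), i-Pr2NEt (4 equiv), CH2Cl2, 0 °C → rt
Reagents that add atoms: chloromethyl methyl ether, COCCl
Why: O-alkylation of both phenols with the reactive α-chloro ether gives base-stable acetals that tolerate reduction, copper catalysis and alkyllithium reagents.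

**Step 4**
Reactants: 4 1-[3-iodo-4,5-bis(methoxymethoxy)phenyl]ethanone
Product: 5 (R)-1-[3-iodo-4,5-bis(methoxymethoxy)phenyl]ethanol
Conditions: RuCl(p-cymene)[(R,R)-TsDPEN] (1 mol%), HCO2H/Et3N (5:2), DMF, 30 °C
Reagents that add atoms: none
Why: Noyori asymmetric transfer hydrogenation of an aryl methyl ketone, in which the (R,R)-TsDPEN ligand delivers hydride through the CH/π-organised six-membered transition state to the face that gives the (R)-1-arylethanol, without touching the aryl iodide or the MOM acetals.

**Step 5**
Reactants: 6 2',3'-dihydroxyacetophenone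
Product: 7 1-[3-(allyloxy)-2-hydroxyphenyl]ethanone
Conditions: NaH (2.1 equiv), DMSO, rt; allyl bromide (1.0 equiv), rt; 1 M HCl work-up
Reagents that add atoms: allyl bromide, C=CCBr
Why: Regioselective mono-O-alkylation of a catecholate dianion, in which the 3-oxide is the more nucleophilic oxygen because it is neither conjugated with nor chelated to the acetyl group, as known for 2,3-dihydroxybenzaldehyde.

**Step 6**
Reactants: 7 1-[3-(allyloxy)-2-hydroxyphenyl]ethanone
Product: 8 1-[3-(allyloxy)-2-(methoxymethoxy)phenyl]ethanone
Conditions: MOMCl (2 equiv), i-Pr2NEt (3 equiv), CH2Cl2, 0 °C → reflux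
Reagents that add atoms: chloromethyl methyl ether, COCCl
Why: O-alkylation of the remaining, hydrogen-bonded phenol with MOMCl is routine for 2'-hydroxyacetophenones when run with excess reagent at reflux.

**Step 7**
Reactants: 8 1-[3-(allyloxy)-2-(methoxymethoxy)phenyl]ethanone
Product: 9 (S)-1-[3-(allyloxy)-2-(methoxymethoxy)phenyl]ethanol
Conditions: RuCl(p-cymene)[(S,S)-TsDPEN] (2 mol%), HCO2H/Et3N (5:2), DMF, 40 °C
Reagents that add atoms: none
Why: Noyori asymmetric transfer hydrogenation with the enantiomeric (S,S) catalyst should give the (S)-1-arylethanol by the same transition-state model, and this ruthenium hydride does not reduce or isomerise the allyl ether.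

**Step 8**
Reactants: 9 (S)-1-[3-(allyloxy)-2-(methoxymethoxy)phenyl]ethanol
Product: 10 (S)-3-(1-hydroxyethyl)-2-(methoxymethoxy)phenol
Conditions: Pd(PPh3)4 (3 mol%), morpholine (3 equiv), THF, rt
Reagents that add atoms: none
Why: Tsuji–Trost deallylation, in which zerovalent palladium ionises the aryl allyl ether to a π-allyl complex that morpholine captures, frees only the phenol and leaves the carbinol centre and the MOM acetal alone.

**Step 9**
Reactants: 5 (R)-1-[3-iodo-4,5-bis(methoxymethoxy)phenyl]ethanol; 10 (S)-3-(1-hydroxyethyl)-2-(methoxymethoxy)phenol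
Product: 11 (R)-1-{3-[3-((S)-1-hydroxyethyl)-2-(methoxymethoxy)phenoxy]-4,5-bis(methoxymethoxy)phenyl}ethanol
Conditions: CuI (10 mol%), picolinic acid (20 mol%), K3PO4 (2 equiv), DMSO, 85 °C, Ar
Reagents that add atoms: none
Why: Ullmann-type copper-catalysed O-arylation, in which only the phenoxide is formed by K3PO4 and couples with the aryl iodide while the two far less acidic secondary alcohols stay passive, and the picolinate ligand is known to tolerate ortho-substituted partners.

**Step 10**
Reactants: 11 the diaryl ether diol
Product: 12 diaryl ether bis(N,N-diisopropylcarbamate), (R)-carbinol on ring A and (S)-carbinol on ring B, three MOM ethers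
Conditions: i-Pr2NC(O)Cl (3 equiv), Et3N (4 equiv), CH2Cl2, reflux
Reagents that add atoms: N,N-diisopropylcarbamoyl chloride, CC(C)N(C(C)C)C(=O)Cl
Why: O-carbamoylation of both secondary benzylic alcohols in one operation proceeds at oxygen only, so neither carbinol centre is touched.

**Step 11**
Reactants: 13 geraniol
Product: 14 geranyl pinacol boronate, 2-[(2E)-3,7-dimethylocta-2,6-dien-1-yl]-4,4,5,5-tetramethyl-1,3,2-dioxaborolane
Conditions: B2pin2 (1.2 equiv), Pd(MeCN)4(BF4)2 (5 mol%), DMSO/MeOH (1:1), 40 °C
Reagents that add atoms: bis(pinacolato)diboron, CC1(C)OB(OC1(C)C)B1OC(C)(C)C(C)(C)O1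
Why: Palladium-catalysed allylic C–OH borylation via an η3-allyl palladium intermediate places boron at the less hindered primary terminus and keeps the E geometry of the syn-allyl complex.

**Step 12**
Reactants: 14 geranyl pinacol boronate
Product: 16 (E)-homogeranyl pinacol boronate, 2-[(3E)-4,8-dimethylnona-3,7-dien-1-yl]-4,4,5,5-tetramethyl-1,3,2-dioxaborolane, via lithium chloromethyl boronate complex 15 (not isolated)
Conditions: BrCH2Cl (1.5 equiv), n-BuLi (1.3 equiv), THF, −78 °C → rt
Reagents that add atoms: bromochloromethane, ClCBr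
Why: Matteson homologation, in which LiCH2Cl made in the flask by bromine–lithium exchange adds to boron and the allylic CH2 of complex 15 then migrates 1,2 with loss of chloride, a shift at the α-carbon that leaves the E olefin in place.

**Step 13**
Reactants: 12 diaryl ether bis(N,N-diisopropylcarbamate); 16 (E)-homogeranyl pinacol boronate
Product: 19 diaryl ether bis(tertiary pinacol boronate) carrying both homogeranyl chains, via dilithiated bis-carbamate 17 (not isolated), via bis-boronate ate complex 18 (not isolated)
Conditions: s-BuLi (2.6 equiv), Et2O, −78 °C; 16 (3 equiv), −78 °C; MgBr2·OEt2/MeOH, −78 °C → rt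
Reagents that add atoms: none
Why: s-BuLi, guided by each carbamoyl oxygen, removes the two benzylic α-oxygen hydrogens with retention to give the configurationally stable dilithio species 17, and each C–Li bond takes up boronate 16 on the lithium-bearing face to give the bis-ate complex 18. On warming, each homogeranyl CH2 migrates from boron to carbon anti-periplanar to the departing carbamate (1,2-metallate rearrangement), so both C(quaternary)–CH2 bonds form with inversion at carbon while boron sits where hydrogen was. The closest known reaction type is the lithiation–borylation of enantioenriched secondary benzylic carbamates with primary alkyl pinacol boronates (Hoppe lithiation joined to a Matteson-type shift), here run at two sites of one molecule; no ring closes. Each new stereocentre is controlled only by its own carbinol centre, the (R)-carbamate on ring A giving the (R)-boronate and the (S)-carbamate on ring B the (S)-boronate. The step needs benzylic rather than ring metalation, which the complex-induced proximity of the carbamate and the far higher acidity of the benzylic α-oxygen C–H at −78 °C in Et2O without diamine should secure. It also needs the ate complexes not to revert, which MgBr2/MeOH secures by speeding the shift and protonating any released benzyllithium before it can racemise and re-add.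

**Step 14**
Reactants: 19 diaryl ether bis(tertiary pinacol boronate)
Product: 22 tris-MOM ether of the target, via bis-vinyl boronate ate complex 20 (not isolated), via bis(β-iodoalkyl boronate) 21 (not isolated)
Conditions: CH2=CHMgBr (8 equiv), THF, rt; I2 (8 equiv), MeOH, −78 °C; NaOMe (16 equiv), MeOH, −78 °C → rt; aq. Na2S2O3
Reagents that add atoms: vinylmagnesium bromide, C=C[Mg]Br
Why: Zweifel olefination, in which vinyl adds to each boron (complex 20), iodonium formation triggers 1,2-migration of the tertiary benzylic carbon with retention (21), and methoxide-induced anti elimination of boron and iodide leaves a vinyl group exactly where each boron was.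

**Step 15**
Reactants: 22 tris-MOM ether of the target
Product: 23 CNP0325484.1, 5-[(3R,6E)-3,7,11-trimethyldodeca-1,6,10-trien-3-yl]-3-{2-hydroxy-3-[(3S,6E)-3,7,11-trimethyldodeca-1,6,10-trien-3-yl]phenoxy}benzene-1,2-diol
Conditions: conc. HCl (3 equiv), degassed MeOH/THF, rt → 40 °C, Ar
Reagents that add atoms: none
Why: Acid-catalysed transacetalisation of the three aryl MOM acetals to methanol frees the phenols under conditions too mild to protonate the trisubstituted or terminal olefins, and the quaternary centres cannot ionise or epimerise.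

**Compound list**
1 | acetovanillone, 1-(4-hydroxy-3-methoxyphenyl)ethanone | CC(=O)c1ccc(O)c(OC)c1 | starting material
2 | 5-iodoacetovanillone, 1-(4-hydroxy-3-iodo-5-methoxyphenyl)ethanone | CC(=O)c1cc(I)c(O)c(OC)c1 | intermediate
3 | 1-(3,4-dihydroxy-5-iodophenyl)ethanone | CC(=O)c1cc(O)c(O)c(I)c1 | intermediate
4 | 1-[3-iodo-4,5-bis(methoxymethoxy)phenyl]ethanone | CC(=O)c1cc(OCOC)c(OCOC)c(I)c1 | intermediate
5 | (R)-1-[3-iodo-4,5-bis(methoxymethoxy)phenyl]ethanol | C[C@@H](O)c1cc(OCOC)c(OCOC)c(I)c1 | intermediate
6 | 2',3'-dihydroxyacetophenone | CC(=O)c1cccc(O)c1O | starting material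
7 | 1-[3-(allyloxy)-2-hydroxyphenyl]ethanone | CC(=O)c1cccc(OCC=C)c1O | intermediate
8 | 1-[3-(allyloxy)-2-(methoxymethoxy)phenyl]ethanone | CC(=O)c1cccc(OCC=C)c1OCOC | intermediate
9 | (S)-1-[3-(allyloxy)-2-(methoxymethoxy)phenyl]ethanol | C[C@H](O)c1cccc(OCC=C)c1OCOC | intermediate
10 | (S)-3-(1-hydroxyethyl)-2-(methoxymethoxy)phenol | C[C@H](O)c1cccc(O)c1OCOC | intermediate
11 | (R)-1-{3-[3-((S)-1-hydroxyethyl)-2-(methoxymethoxy)phenoxy]-4,5-bis(methoxymethoxy)phenyl}ethanol | C[C@@H](O)c1cc(OCOC)c(OCOC)c(Oc2cccc([C@H](C)O)c2OCOC)c1 | intermediate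
12 | bis(N,N-diisopropylcarbamate) of 11, (R) on ring A and (S) on ring B | C[C@@H](OC(=O)N(C(C)C)C(C)C)c1cc(OCOC)c(OCOC)c(Oc2cccc([C@H](C)OC(=O)N(C(C)C)C(C)C)c2OCOC)c1 | intermediate
13 | geraniol | CC(C)=CCC/C(C)=C/CO | starting material
14 | geranyl pinacol boronate | CC(C)=CCC/C(C)=C/CB1OC(C)(C)C(C)(C)O1 | intermediate
15 | lithium (chloromethyl)(geranyl) pinacol boronate complex (formed in the flask) | [Li+].ClC[B-]1(C/C=C(\C)CCC=C(C)C)OC(C)(C)C(C)(C)O1 | intermediate
16 | (E)-homogeranyl pinacol boronate | CC(C)=CCC/C(C)=C/CCB1OC(C)(C)C(C)(C)O1 | intermediate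
17 | dilithiated bis-carbamate, lithium in place of each benzylic hydrogen with retention (formed in the flask) | C[C@@]([Li])(OC(=O)N(C(C)C)C(C)C)c1cc(OCOC)c(OCOC)c(Oc2cccc([C@]([Li])(C)OC(=O)N(C(C)C)C(C)C)c2OCOC)c1 | intermediate
18 | dilithium bis-boronate ate complex, each benzylic carbon bonded to a borate bearing homogeranyl and pinacolato (formed in the flask) | [Li+].[Li+].C[C@@]([B-]1(CC/C=C(\C)CCC=C(C)C)OC(C)(C)C(C)(C)O1)(OC(=O)N(C(C)C)C(C)C)c1cc(OCOC)c(OCOC)c(Oc2cccc([C@]([B-]3(CC/C=C(\C)CCC=C(C)C)OC(C)(C)C(C)(C)O3)(C)OC(=O)N(C(C)C)C(C)C)c2OCOC)c1 | intermediate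
19 | diaryl ether bis(tertiary pinacol boronate), each benzylic carbon bearing CH3, Bpin and (E)-homogeranyl, (R) on ring A and (S) on ring B, three MOM ethers | C[C@](B1OC(C)(C)C(C)(C)O1)(CC/C=C(\C)CCC=C(C)C)c1cc(OCOC)c(OCOC)c(Oc2cccc([C@](C)(B3OC(C)(C)C(C)(C)O3)CC/C=C(\C)CCC=C(C)C)c2OCOC)c1 | intermediate
20 | bis(bromomagnesium) bis-vinyl boronate ate complex of 19 (formed in the flask) | C[C@]([B-]1(C=C)OC(C)(C)C(C)(C)O1)(CC/C=C(\C)CCC=C(C)C)c1cc(OCOC)c(OCOC)c(Oc2cccc([C@](C)([B-]3(C=C)OC(C)(C)C(C)(C)O3)CC/C=C(\C)CCC=C(C)C)c2OCOC)c1.[Mg+2].[Mg+2].[Br-].[Br-] | intermediate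
21 | bis(β-iodoalkyl pinacol boronate), each quaternary carbon bearing CH(Bpin)CH2I, mixture of epimers at the boron-bearing carbons (formed in the flask) | C[C@](C(CI)B1OC(C)(C)C(C)(C)O1)(CC/C=C(\C)CCC=C(C)C)c1cc(OCOC)c(OCOC)c(Oc2cccc([C@](C)(C(CI)B3OC(C)(C)C(C)(C)O3)CC/C=C(\C)CCC=C(C)C)c2OCOC)c1 | intermediate
22 | tris-MOM ether of the target, (R) on ring A and (S) on ring B | C[C@](C=C)(CC/C=C(\C)CCC=C(C)C)c1cc(OCOC)c(OCOC)c(Oc2cccc([C@](C)(C=C)CC/C=C(\C)CCC=C(C)C)c2OCOC)c1 | intermediate
23 | CNP0325484.1 | C=C[C@@](C)(CC/C=C(\C)CCC=C(C)C)c1cc(O)c(O)c(Oc2cccc([C@](C)(C=C)CC/C=C(\C)CCC=C(C)C)c2O)c1 | target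

**Totals**
Total step count: 15. Longest linear sequence: 9 steps (steps 1–4, 9, 10, 13, 14, 15).

**Steps most likely to fail**

1. Step 13. Ring metalation next to the MOM ethers may compete with the second benzylic deprotonation, and the ortho-substituted ring B centre may lose configuration through reversible boronate complexation. The fallback installs one chain at a time, so only a monolithio species is ever needed; it sets out from 5 and returns at 22.
   - Carbamoylation of 5 alone (i-Pr2NC(O)Cl, Et3N) would give (R)-1-[3-iodo-4,5-bis(methoxymethoxy)phenyl]ethyl N,N-diisopropylcarbamate F1.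
   - Ullmann coupling of F1 with 10 under the step 9 conditions would give the diaryl ether mono-carbamate with a free (S)-carbinol on ring B F2.
   - Lithiation–borylation of F2 with s-BuLi (2.2 equiv, the first only forming the ring B lithium alkoxide) and 16 would give the ring A tertiary boronate alcohol F3.
   - Zweifel olefination would give the ring A vinyl alcohol F4, and carbamoylation the ring B carbamate F5.
   - A second single lithiation–borylation with 16 would give the ring B tertiary boronate F6, and a second Zweifel olefination 22.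

2. Step 14. Vinyl addition may stall at the crowded ring B boron, and iodine may be consumed by the chain olefins or the electron-rich rings. The fallback avoids iodine altogether, setting out from 19 and returning at 22.
   - Double Matteson homologation of 19 with LiCH2Cl (BrCH2Cl, n-BuLi, THF, −78 °C → rt) would give the bis(primary neopentyl-type pinacol boronate) F7.
   - Oxidation with NaBO3·4H2O in THF/H2O would give the diol F8.
   - Dess–Martin periodinane would give the dialdehyde F9, which has no α-hydrogen and cannot epimerise.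
   - Wittig methylenation with Ph3P=CH2 would give 22.

3. Step 9. Coupling at copper between two ortho-oxygenated partners may be sluggish, with protodeiodination taking over. The fallback reverses the role of ring A and couples oxidatively at room temperature, setting out from 5 and returning at 11.
   - Iodine–magnesium exchange on 5 with i-PrMgCl·LiCl (2.2 equiv, THF, −20 °C), trapping with B(OMe)3 and mild aqueous work-up would give (R)-[5-(1-hydroxyethyl)-2,3-bis(methoxymethoxy)phenyl]boronic acid F10.
   - Chan–Lam–Evans coupling of F10 with 10 (Cu(OAc)2, pyridine, 4 Å molecular sieves, CH2Cl2, air, rt) would give 11.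

**Further compounds**
F1 | step 13 | (R)-1-[3-iodo-4,5-bis(methoxymethoxy)phenyl]ethyl N,N-diisopropylcarbamate | C[C@@H](OC(=O)N(C(C)C)C(C)C)c1cc(OCOC)c(OCOC)c(I)c1
F2 | step 13 | diaryl ether with (R)-carbamate on ring A and free (S)-carbinol on ring B | C[C@@H](OC(=O)N(C(C)C)C(C)C)c1cc(OCOC)c(OCOC)c(Oc2cccc([C@H](C)O)c2OCOC)c1
F3 | step 13 | ring A tertiary pinacol boronate with homogeranyl chain, free (S)-carbinol on ring B | C[C@](B1OC(C)(C)C(C)(C)O1)(CC/C=C(\C)CCC=C(C)C)c1cc(OCOC)c(OCOC)c(Oc2cccc([C@H](C)O)c2OCOC)c1
F4 | step 13 | ring A vinyl quaternary compound, free (S)-carbinol on ring B | C[C@](C=C)(CC/C=C(\C)CCC=C(C)C)c1cc(OCOC)c(OCOC)c(Oc2cccc([C@H](C)O)c2OCOC)c1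
F5 | step 13 | ring A vinyl quaternary compound, (S)-N,N-diisopropylcarbamate on ring B | C[C@](C=C)(CC/C=C(\C)CCC=C(C)C)c1cc(OCOC)c(OCOC)c(Oc2cccc([C@H](C)OC(=O)N(C(C)C)C(C)C)c2OCOC)c1
F6 | step 13 | ring A vinyl quaternary compound, ring B tertiary pinacol boronate with homogeranyl chain | C[C@](C=C)(CC/C=C(\C)CCC=C(C)C)c1cc(OCOC)c(OCOC)c(Oc2cccc([C@](C)(B3OC(C)(C)C(C)(C)O3)CC/C=C(\C)CCC=C(C)C)c2OCOC)c1
F7 | step 14 | bis(primary pinacol boronate), CH2Bpin on each quaternary carbon | C[C@](CB1OC(C)(C)C(C)(C)O1)(CC/C=C(\C)CCC=C(C)C)c1cc(OCOC)c(OCOC)c(Oc2cccc([C@](C)(CB3OC(C)(C)C(C)(C)O3)CC/C=C(\C)CCC=C(C)C)c2OCOC)c1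
F8 | step 14 | diol, CH2OH on each quaternary carbon | C[C@](CO)(CC/C=C(\C)CCC=C(C)C)c1cc(OCOC)c(OCOC)c(Oc2cccc([C@](C)(CO)CC/C=C(\C)CCC=C(C)C)c2OCOC)c1
F9 | step 14 | dialdehyde, CHO on each quaternary carbon | C[C@](C=O)(CC/C=C(\C)CCC=C(C)C)c1cc(OCOC)c(OCOC)c(Oc2cccc([C@](C)(C=O)CC/C=C(\C)CCC=C(C)C)c2OCOC)c1
F10 | step 9 | (R)-[5-(1-hydroxyethyl)-2,3-bis(methoxymethoxy)phenyl]boronic acid | C[C@@H](O)c1cc(OCOC)c(OCOC)c(B(O)O)c1
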